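**Plan**

- Retrosynthesis: ring A is numbered C1′ to C6′ (butyryl on C1′, geranyl on C3′, bridging CH2 on C5′, oxygen on C2′, C4′ and C6′). It is a benzene with strictly alternating oxygen and carbon substituents, the pattern that one ketene carbonyl and two ynol ether oxygens deliver, and it is cut at C3′–C4′, C1′–C2′ and C4′–C5′ into a 3-siloxycyclobutenone and a geranyl siloxyalkyne.
- The cyclobutenone is cut across its four-membered ring into a ring B propanoyl ketene and a ketal-bearing siloxyalkyne. Ring B is cut at the bond from its quaternary carbon to geranyl and at the ring–side-chain bond, back to a methylated acetylphloroglucinol.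
- Forward: the aromatic ring B precursor receives the three-carbon acid chain and is dearomatised by C-geranylation. The cyclobutenone is then built on the chain, ring A is closed last by benzannulation, and hydrolysis and desilylation finish the route.
- Stereochemistry: the only stereocentre (quaternary carbon of ring B) is set by ligand-controlled palladium allylation. The E-alkenes come in with geranyl acetate and geranyl bromide, and the cyclobutenone centre is erased.

Key step: step 12

Remark: Ger = (2E)-3,7-dimethylocta-2,6-dien-1-yl; TIPS = triisopropylsilyl; ring B is numbered B1–B6 with acetyl on B2, methyl and Ger on B4 and the bridging carbon on B6; RB = (3R)-5-acetyl-3-Ger-2,6-dimethoxy-3-methyl-4-oxocyclohexa-1,5-dien-1-yl.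
Remark: ring B is carried as the B1,B5-di-O-methyl 2,4-dienone (B3 ketone), because this is the enol ether isomer that a regiodefined aromatic precursor delivers; the final hydrolysis gives the same triketone from any enol ether isomer.
Remark: the absolute sense of induction in step 5 has to be assigned by experiment; the ligand antipode that gives the (R)-dienone is then used.
Remark: cyclobutenone 22 is used as the mixture of epimers at its hydrogen-bearing ring carbon.

**Route**

Step 1
Reactants: 1 1-(2,4,6-trihydroxy-3-methylphenyl)ethan-1-one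
Product: 2 1-(2-hydroxy-4,6-dimethoxy-3-methylphenyl)ethan-1-one
Conditions: Me2SO4 (2.05 equiv), K2CO3 (2.2 equiv), acetone, reflux
Reagents that add atoms: dimethyl sulfate COS(=O)(=O)OC
Why: Williamson O-methylation should take the non-chelated 4-hydroxyl and the less hindered 6-hydroxyl, while the 2-hydroxyl wedged between acetyl and methyl stays hydrogen-bonded to the ketone and is kept for the dearomatisation.

Step 2
Reactants: 2 1-(2-hydroxy-4,6-dimethoxy-3-methylphenyl)ethan-1-one
Product: 3 1-(2-hydroxy-5-iodo-4,6-dimethoxy-3-methylphenyl)ethan-1-one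
Conditions: N-iodosuccinimide (1.05 equiv), MeCN, 0 °C to rt
Reagents that add atoms: N-iodosuccinimide O=C1CCC(=O)N1I
Why: electrophilic aromatic iodination can only take place at the single free ring carbon, which is para to the phenol and ortho to both methoxy groups.

Step 3
Reactants: 3 1-(2-hydroxy-5-iodo-4,6-dimethoxy-3-methylphenyl)ethan-1-one; 4 acrylic acid
Product: 5 (2E)-3-(3-acetyl-4-hydroxy-2,6-dimethoxy-5-methylphenyl)prop-2-enoic acid
Conditions: Pd(OAc)2 (5 mol %), P(o-tolyl)3 (10 mol %), Et3N (3.5 equiv), DMF, 90 °C; 1 M HCl work-up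
Reagents that add atoms: none
Why: the Mizoroki–Heck reaction of aryl iodides with acrylic acid tolerates two ortho substituents and a free phenol, and syn β-hydride elimination should give the E-acid.

Step 4
Reactants: 5 (2E)-3-(3-acetyl-4-hydroxy-2,6-dimethoxy-5-methylphenyl)prop-2-enoic acid
Product: 6 3-(3-acetyl-4-hydroxy-2,6-dimethoxy-5-methylphenyl)propanoic acid
Conditions: H2 (1 atm), 10% Pd on carbon, EtOAc, rt
Reagents that add atoms: none
Why: catalytic hydrogenation saturates the cinnamic double bond far faster than it touches the hydrogen-bonded aryl ketone, and no alkene that must survive is present yet.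

Step 5
Reactants: 6 3-(3-acetyl-4-hydroxy-2,6-dimethoxy-5-methylphenyl)propanoic acid; 7 geranyl acetate
Product: 8 3-RB-propanoic acid
Conditions: Pd2(dba)3·CHCl3 (2.5 mol %), N,N'-(trans-cyclohexane-1,2-diyl)bis[2-(diphenylphosphino)benzamide] (7.5 mol %, antipode giving the (R)-dienone), Cs2CO3 (2.2 equiv), 7 (1.05 equiv), degassed THF, 25 °C; aqueous citric acid work-up
Reagents that add atoms: none
Why: Proposed new method: zerovalent palladium ionises 7 to the syn π-geranyl complex, and the caesium phenoxide of 6 attacks its unsubstituted terminus inside the chiral pocket through the ortho carbon B4, the only ring carbon that is activated by the free phenoxide, not acylated and not buried between two methoxy groups, so that the quaternary stereocentre forms under ligand control while O-allylation at phenoxide or carboxylate is undone by re-ionisation; the closest known reactions are the palladium-catalysed intermolecular asymmetric allylic dearomatisation of 1-substituted 2-naphthols with this ligand family (Tsuji–Trost allylation) and the racemic ortho C-allylation of 2,6-disubstituted phenoxides.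

Step 6
Reactants: 9 hex-1-yn-3-ol
Product: 10 hex-1-yn-3-one
Conditions: Dess–Martin periodinane (1.1 equiv), NaHCO3, CH2Cl2, 0 °C to rt; filtered and used as a dried CH2Cl2 solution
Reagents that add atoms: none
Why: the Dess–Martin oxidation of a secondary propargylic alcohol is fast and neutral, so the volatile ynone is not exposed to nucleophiles that would add in a conjugate sense.

Step 7
Reactants: 10 hex-1-yn-3-one
Product: 11 2-ethynyl-2-propyl-1,3-dioxolane
Conditions: Me3SiOCH2CH2OSiMe3 (1.3 equiv), Me3SiOTf (3 mol %), CH2Cl2, −78 to −30 °C; pyridine quench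
Reagents that add atoms: 1,2-bis(trimethylsilyloxy)ethane C[Si](C)(C)OCCO[Si](C)(C)C
Why: silyl triflate-catalysed ketalisation with the bis-silyl ether of ethylene glycol runs aprotically at low temperature, which avoids conjugate addition of the diol to the ynone, and is driven by formation of hexamethyldisiloxane.

Step 8
Reactants: 11 2-ethynyl-2-propyl-1,3-dioxolane
Product: 14 triisopropyl{[(2-propyl-1,3-dioxolan-2-yl)ethynyl]oxy}silane, via lithium acetylide 12 (not isolated), via lithium ynolate 13 (not isolated)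
Conditions: LiN(SiMe3)2 (2.1 equiv), THF, −78 °C; t-BuOOH (1.0 equiv), −78 to 0 °C; i-Pr3SiOTf (1.1 equiv), −78 to 0 °C; chromatography on Et3N-deactivated silica
Reagents that add atoms: tert-butyl hydroperoxide CC(C)(C)OO; triisopropylsilyl trifluoromethanesulfonate CC(C)[Si](OS(=O)(=O)C(F)(F)F)(C(C)C)C(C)C
Why: oxidation of a lithium acetylide by lithium tert-butyl peroxide gives the lithium ynolate, and its O-silylation by the bulky silyl triflate is the standard entry to triisopropylsiloxyalkynes.

Step 9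
Reactants: 15 geranyl bromide
Product: 16 (4E)-5,9-dimethyldeca-4,8-dien-1-yne
Conditions: HC≡CMgBr (0.5 M in THF, 1.5 equiv), CuCl (5 mol %), THF, 0 to 50 °C
Reagents that add atoms: ethynylmagnesium bromide C#C[Mg]Br
Why: copper-catalysed coupling of an alkynyl Grignard reagent with a primary allylic bromide takes place at the unsubstituted terminus and so keeps the E-trisubstituted alkene of the geranyl unit.

Step 10
Reactants: 16 (4E)-5,9-dimethyldeca-4,8-dien-1-yne
Product: 19 {[(4E)-5,9-dimethyldeca-4,8-dien-1-yn-1-yl]oxy}triisopropylsilane, via lithium acetylide 17 (not isolated), via lithium ynolate 18 (not isolated)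
Conditions: LiN(SiMe3)2 (2.1 equiv), THF, −78 °C; t-BuOOH (1.0 equiv), −78 to 0 °C; i-Pr3SiOTf (1.1 equiv), −78 to 0 °C; chromatography on Et3N-deactivated silica
Reagents that add atoms: tert-butyl hydroperoxide CC(C)(C)OO; triisopropylsilyl trifluoromethanesulfonate CC(C)[Si](OS(=O)(=O)C(F)(F)F)(C(C)C)C(C)C
Why: the same acetylide oxidation and O-silylation apply, and the silylamide base is too weak to metalate the CH2 group between alkyne and alkene.

Step 11
Reactants: 8 3-RB-propanoic acid; 14 triisopropyl{[(2-propyl-1,3-dioxolan-2-yl)ethynyl]oxy}silane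
Product: 22 4-(RB-methyl)-2-(2-propyl-1,3-dioxolan-2-yl)-3-(TIPS-oxy)cyclobut-2-en-1-one (both C4 epimers), via acid chloride 20 (not isolated), via ketene 21 (not isolated)
Conditions: 1-chloro-N,N,2-trimethylprop-1-en-1-amine (1.1 equiv), CH2Cl2, 0 °C to rt; then 14 (1.3 equiv), Et3N (1.5 equiv, syringe pump), CH2Cl2, rt
Reagents that add atoms: none
Why: the α-chloroenamine gives the acid chloride without free HCl, dehydrochlorination gives the monosubstituted ketene, and the electron-rich β-carbon of the siloxyalkyne attacks the ketene carbonyl carbon, so the [2+2] cycloaddition should give the 3-siloxycyclobutenone with the ketal on C2 and the ring B methylene on C4.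

Step 12
Reactants: 22 4-(RB-methyl)-2-(2-propyl-1,3-dioxolan-2-yl)-3-(TIPS-oxy)cyclobut-2-en-1-one; 19 {[(4E)-5,9-dimethyldeca-4,8-dien-1-yn-1-yl]oxy}triisopropylsilane
Product: 27 2-Ger-4-(2-propyl-1,3-dioxolan-2-yl)-6-(RB-methyl)-3,5-bis(TIPS-oxy)phenol, via vinylketene 23 (not isolated), via vinylcyclobutenone 24 (not isolated), via dienylketene 25 (not isolated), via cyclohexadienone 26 (not isolated)
Conditions: 19 (1.5 equiv), toluene (0.2 M), argon, sealed tube, 80 °C, then 110 °C if 24 accumulates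
Reagents that add atoms: none
Why: Heating opens 22 by conrotatory four-electron electrocyclic cleavage of its ring bond C1–C4 to vinylketene 23, which erases the ring stereocentre so that both epimers converge. The nucleophilic β-carbon of 19 adds to the ketene carbonyl carbon and the [2+2] cycloaddition gives vinylcyclobutenone 24, forming the ring A bonds C3′–C4′ and C1′–C2′. A second four-electron opening gives dienylketene 25, whose thermally allowed disrotatory six-electron electrocyclisation closes ring A at C4′–C5′ to cyclohexadienone 26, and tautomerisation gives phenol 27; this is the Danheiser benzannulation in its siloxyalkyne form. No stereocentre that survives is created, and the B4 centre is a spectator because the medium is neutral and free of electrophiles. The step needs head-to-tail regiochemistry and capture of the ketene by the alkyne and not by one of the four trisubstituted alkenes; both follow from the polarisation of the ynol ether, whose β-carbon is the only strong nucleophile present. An excess of 19 is used so that 23, whose α-carbon is crowded by the ketal, is trapped before it acylates the product phenol.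

Step 13
Reactants: 27 2-Ger-4-(2-propyl-1,3-dioxolan-2-yl)-6-(RB-methyl)-3,5-bis(TIPS-oxy)phenol
Product: 28 1-[3-Ger-4-hydroxy-5-{[(3R)-5-acetyl-3-Ger-2,4-dihydroxy-3-methyl-6-oxocyclohexa-1,4-dien-1-yl]methyl}-2,6-bis(TIPS-oxy)phenyl]butan-1-one
Conditions: 1 M aqueous HCl–THF (1:4), 30 °C
Reagents that add atoms: water O
Why: acid-catalysed hydrolysis should cleave the aryl-stabilised dioxolane and both vinylogous methyl esters of ring B by addition of water and loss of ethylene glycol or methanol, while aryl TIPS ethers and isolated trisubstituted alkenes tolerate dilute aqueous acid at this temperature.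

Step 14
Reactants: 28 1-[3-Ger-4-hydroxy-5-{[(3R)-5-acetyl-3-Ger-2,4-dihydroxy-3-methyl-6-oxocyclohexa-1,4-dien-1-yl]methyl}-2,6-bis(TIPS-oxy)phenyl]butan-1-one
Product: 29 1-[3-Ger-2,4,6-trihydroxy-5-{[(3R)-5-acetyl-3-Ger-2,4-dihydroxy-3-methyl-6-oxocyclohexa-1,4-dien-1-yl]methyl}phenyl]butan-1-one (CNP0209203.1)
Conditions: Bu4NF (2.2 equiv), AcOH (2.5 equiv), THF, 0 °C, argon
Reagents that add atoms: none
Why: fluoride cleaves the two aryl silyl ethers quickly at 0 °C, and the acetic acid buffer keeps the acylphloroglucinol and the β-triketone protonated so that they are neither oxidised nor cyclised onto the geranyl groups.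

**Compound list**

1 | 1-(2,4,6-trihydroxy-3-methylphenyl)ethan-1-one | CC(=O)c1c(O)cc(O)c(C)c1O | starting material
2 | 1-(2-hydroxy-4,6-dimethoxy-3-methylphenyl)ethan-1-one | CC(=O)c1c(O)c(C)c(OC)cc1OC | intermediate
3 | 1-(2-hydroxy-5-iodo-4,6-dimethoxy-3-methylphenyl)ethan-1-one | CC(=O)c1c(O)c(C)c(OC)c(I)c1OC | intermediate
4 | acrylic acid | C=CC(=O)O | starting material
5 | (2E)-3-(3-acetyl-4-hydroxy-2,6-dimethoxy-5-methylphenyl)prop-2-enoic acid | CC(=O)c1c(O)c(C)c(OC)c(/C=C/C(=O)O)c1OC | intermediate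
6 | 3-(3-acetyl-4-hydroxy-2,6-dimethoxy-5-methylphenyl)propanoic acid | CC(=O)c1c(O)c(C)c(OC)c(CCC(=O)O)c1OC | intermediate
7 | geranyl acetate | CC(=O)OC/C=C(\C)CCC=C(C)C | starting material
8 | 3-[(3R)-5-acetyl-3-Ger-2,6-dimethoxy-3-methyl-4-oxocyclohexa-1,5-dien-1-yl]propanoic acid (3-RB-propanoic acid) | OC(=O)CCC1=C(OC)[C@@](C)(C/C=C(\C)CCC=C(C)C)C(=O)C(C(C)=O)=C1OC | intermediate
9 | hex-1-yn-3-ol | CCCC(O)C#C | starting material
10 | hex-1-yn-3-one | CCCC(=O)C#C | intermediate
11 | 2-ethynyl-2-propyl-1,3-dioxolane | CCCC1(C#C)OCCO1 | intermediate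
12 | lithium (2-propyl-1,3-dioxolan-2-yl)acetylide | CCCC1(C#C[Li])OCCO1 | intermediate
13 | lithium 2-(2-propyl-1,3-dioxolan-2-yl)ethynolate | CCCC1(C#CO[Li])OCCO1 | intermediate
14 | triisopropyl{[(2-propyl-1,3-dioxolan-2-yl)ethynyl]oxy}silane | CCCC1(C#CO[Si](C(C)C)(C(C)C)C(C)C)OCCO1 | intermediate
15 | geranyl bromide | BrC/C=C(\C)CCC=C(C)C | starting material
16 | (4E)-5,9-dimethyldeca-4,8-dien-1-yne | C#CC/C=C(\C)CCC=C(C)C | intermediate
17 | lithium (4E)-5,9-dimethyldeca-4,8-dien-1-yn-1-ide | [Li]C#CC/C=C(\C)CCC=C(C)C | intermediate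
18 | lithium (4E)-5,9-dimethyldeca-4,8-dien-1-yn-1-olate | [Li]OC#CC/C=C(\C)CCC=C(C)C | intermediate
19 | {[(4E)-5,9-dimethyldeca-4,8-dien-1-yn-1-yl]oxy}triisopropylsilane | CC(C)[Si](OC#CC/C=C(\C)CCC=C(C)C)(C(C)C)C(C)C | intermediate
20 | 3-RB-propanoyl chloride | ClC(=O)CCC1=C(OC)[C@@](C)(C/C=C(\C)CCC=C(C)C)C(=O)C(C(C)=O)=C1OC | intermediate
21 | 3-RB-prop-1-en-1-one (monosubstituted ketene) | O=C=CCC1=C(OC)[C@@](C)(C/C=C(\C)CCC=C(C)C)C(=O)C(C(C)=O)=C1OC | intermediate
22 | 4-(RB-methyl)-2-(2-propyl-1,3-dioxolan-2-yl)-3-(TIPS-oxy)cyclobut-2-en-1-one, both C4 epimers | O=C1C(C2(CCC)OCCO2)=C(O[Si](C(C)C)(C(C)C)C(C)C)C1CC3=C(OC)[C@@](C)(C/C=C(\C)CCC=C(C)C)C(=O)C(C(C)=O)=C3OC | intermediate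
23 | 2-(2-propyl-1,3-dioxolan-2-yl)-3-(TIPS-oxy)-5-RB-penta-1,3-dien-1-one (vinylketene) | O=C=C(C1(CCC)OCCO1)/C(O[Si](C(C)C)(C(C)C)C(C)C)=C/CC2=C(OC)[C@@](C)(C/C=C(\C)CCC=C(C)C)C(=O)C(C(C)=O)=C2OC | intermediate
24 | 2-Ger-4-(2-propyl-1,3-dioxolan-2-yl)-3-(TIPS-oxy)-4-[1-(TIPS-oxy)-3-RB-prop-1-en-1-yl]cyclobut-2-en-1-one | O=C1C(C/C=C(\C)CCC=C(C)C)=C(O[Si](C(C)C)(C(C)C)C(C)C)C1(C2(CCC)OCCO2)/C(O[Si](C(C)C)(C(C)C)C(C)C)=C/CC3=C(OC)[C@@](C)(C/C=C(\C)CCC=C(C)C)C(=O)C(C(C)=O)=C3OC | intermediate
25 | 2-Ger-4-(2-propyl-1,3-dioxolan-2-yl)-3,5-bis(TIPS-oxy)-7-RB-hepta-1,3,5-trien-1-one (dienylketene) | O=C=C(C/C=C(\C)CCC=C(C)C)/C(O[Si](C(C)C)(C(C)C)C(C)C)=C(C1(CCC)OCCO1)\C(O[Si](C(C)C)(C(C)C)C(C)C)=C\CC2=C(OC)[C@@](C)(C/C=C(\C)CCC=C(C)C)C(=O)C(C(C)=O)=C2OC | intermediate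
26 | 2-Ger-4-(2-propyl-1,3-dioxolan-2-yl)-6-(RB-methyl)-3,5-bis(TIPS-oxy)cyclohexa-2,4-dien-1-one | O=C1C(C/C=C(\C)CCC=C(C)C)=C(O[Si](C(C)C)(C(C)C)C(C)C)C(C2(CCC)OCCO2)=C(O[Si](C(C)C)(C(C)C)C(C)C)C1CC3=C(OC)[C@@](C)(C/C=C(\C)CCC=C(C)C)C(=O)C(C(C)=O)=C3OC | intermediate
27 | 2-Ger-4-(2-propyl-1,3-dioxolan-2-yl)-6-(RB-methyl)-3,5-bis(TIPS-oxy)phenol | Oc1c(C/C=C(\C)CCC=C(C)C)c(O[Si](C(C)C)(C(C)C)C(C)C)c(C2(CCC)OCCO2)c(O[Si](C(C)C)(C(C)C)C(C)C)c1CC3=C(OC)[C@@](C)(C/C=C(\C)CCC=C(C)C)C(=O)C(C(C)=O)=C3OC | intermediate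
28 | 1-[3-Ger-4-hydroxy-5-{[(3R)-5-acetyl-3-Ger-2,4-dihydroxy-3-methyl-6-oxocyclohexa-1,4-dien-1-yl]methyl}-2,6-bis(TIPS-oxy)phenyl]butan-1-one | CCCC(=O)c1c(O[Si](C(C)C)(C(C)C)C(C)C)c(C/C=C(\C)CCC=C(C)C)c(O)c(CC2=C(O)[C@@](C)(C/C=C(\C)CCC=C(C)C)C(O)=C(C(C)=O)C2=O)c1O[Si](C(C)C)(C(C)C)C(C)C | intermediate
29 | 1-[3-Ger-2,4,6-trihydroxy-5-{[(3R)-5-acetyl-3-Ger-2,4-dihydroxy-3-methyl-6-oxocyclohexa-1,4-dien-1-yl]methyl}phenyl]butan-1-one (CNP0209203.1) | CCCC(=O)c1c(O)c(C/C=C(\C)CCC=C(C)C)c(O)c(CC2=C(O)[C@@](C)(C/C=C(\C)CCC=C(C)C)C(O)=C(C(C)=O)C2=O)c1O | target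

**Step count and risks**

Total step count: 14. Longest linear sequence: 9 steps (steps 1–5 and 11–14); the two siloxyalkynes take 3 steps (6–8) and 2 steps (9–10).

Steps most likely to fail:

1. Step 5 (labelled step). The π-geranyl palladium cation may be captured at the phenoxide oxygen or at the para carbon B6 instead of B4. The two faces of the phenoxide may also be poorly differentiated, and π–σ–π equilibration of the allyl complex may scramble the E-alkene. The fallback uses known chemistry, sets out from 6 and 15 and returns at 8. Compound 6 is deprotonated twice with NaH in toluene and treated with geranyl bromide 15 (2.3 equiv, a little DMF at the end). The tight sodium phenoxide ion pair alkylates at its ortho carbon in the non-polar solvent and the carboxylate is esterified, which should give the racemic geranyl ester of the dienone acid F1. Pd(PPh3)4 with morpholine removes the allylic ester to give the racemic dienone acid F2. Crystallisation with 1-phenylethylamine (the antipode whose salt with the required acid is the less soluble diastereomer) gives the 1-phenylethylammonium salt of the (R)-acid F3, and aqueous citric acid returns 8.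

2. Step 12 (key step). Capture of vinylketene 23 may be slower than its re-closure or its acylation of the product, because the ketene α-carbon carries the ketal and must bond to a TIPS-oxy-bearing alkyne carbon. Prolonged heating may also start sigmatropic migration of the geranyl group of the ring B 2,4-dienone. The fallback exchanges the roles of the two alkynes, sets out from 8, 19 and 14 and returns at 29. Acid 8 is converted as in step 11, but in the presence of 19, into the 2-geranyl cyclobutenone F4. Heating F4 with 14 places the ketal-bearing alkyne carbon on the unhindered ketene carbonyl carbon and leaves only a CH2 group on the ketene α-carbon, which should give the isomeric phenol F5. Aqueous HCl in THF then gives the isomeric bis-silyl ether F6, and Bu4NF with AcOH gives 29, because all three ring A oxygens end as hydroxyl groups.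

3. Step 11. The monosubstituted ketene 21 may dimerise or be consumed by triethylamine-derived acylammonium enolates before the siloxyalkyne traps it. The fallback replaces the ketene by a keteniminium ion, sets out from 8 and returns at 22. Acid 8 is converted through chloride 20 and dimethylamine into the N,N-dimethylamide F7. Tf2O and 2,4,6-collidine in CH2Cl2 at −20 °C give the keteniminium triflate F8, which does not dimerise. Its [2+2] cycloaddition with 14 gives the cyclobuteniminium triflate F9, and buffered aqueous NaHCO3 hydrolyses the iminium to 22.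

**Further compounds**

F1 | step 5 | Ger 3-[5-acetyl-3-Ger-2,6-dimethoxy-3-methyl-4-oxocyclohexa-1,5-dien-1-yl]propanoate, racemic | CC(=O)C1=C(OC)C(CCC(=O)OC/C=C(\C)CCC=C(C)C)=C(OC)C(C)(C/C=C(\C)CCC=C(C)C)C1=O
F2 | step 5 | 3-[5-acetyl-3-Ger-2,6-dimethoxy-3-methyl-4-oxocyclohexa-1,5-dien-1-yl]propanoic acid, racemic | OC(=O)CCC1=C(OC)C(C)(C/C=C(\C)CCC=C(C)C)C(=O)C(C(C)=O)=C1OC
F3 | step 5 | 1-phenylethylammonium 3-RB-propanoate (one antipode of the amine, whose configuration the SMILES omits) | CC([NH3+])c1ccccc1.[O-]C(=O)CCC1=C(OC)[C@@](C)(C/C=C(\C)CCC=C(C)C)C(=O)C(C(C)=O)=C1OC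
F4 | step 12 | 2-Ger-4-(RB-methyl)-3-(TIPS-oxy)cyclobut-2-en-1-one | O=C1C(C/C=C(\C)CCC=C(C)C)=C(O[Si](C(C)C)(C(C)C)C(C)C)C1CC3=C(OC)[C@@](C)(C/C=C(\C)CCC=C(C)C)C(=O)C(C(C)=O)=C3OC
F5 | step 12 | 4-Ger-2-(2-propyl-1,3-dioxolan-2-yl)-6-(RB-methyl)-3,5-bis(TIPS-oxy)phenol | Oc1c(C2(CCC)OCCO2)c(O[Si](C(C)C)(C(C)C)C(C)C)c(C/C=C(\C)CCC=C(C)C)c(O[Si](C(C)C)(C(C)C)C(C)C)c1CC3=C(OC)[C@@](C)(C/C=C(\C)CCC=C(C)C)C(=O)C(C(C)=O)=C3OC
F6 | step 12 | 1-[5-Ger-2-hydroxy-3-{[(3R)-5-acetyl-3-Ger-2,4-dihydroxy-3-methyl-6-oxocyclohexa-1,4-dien-1-yl]methyl}-4,6-bis(TIPS-oxy)phenyl]butan-1-one | CCCC(=O)c1c(O)c(CC2=C(O)[C@@](C)(C/C=C(\C)CCC=C(C)C)C(O)=C(C(C)=O)C2=O)c(O[Si](C(C)C)(C(C)C)C(C)C)c(C/C=C(\C)CCC=C(C)C)c1O[Si](C(C)C)(C(C)C)C(C)C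
F7 | step 11 | N,N-dimethyl-3-RB-propanamide | CN(C)C(=O)CCC1=C(OC)[C@@](C)(C/C=C(\C)CCC=C(C)C)C(=O)C(C(C)=O)=C1OC
F8 | step 11 | N,N-dimethyl-(3-RB-prop-1-en-1-ylidene)ammonium triflate (keteniminium salt) | C[N+](C)=C=CCC1=C(OC)[C@@](C)(C/C=C(\C)CCC=C(C)C)C(=O)C(C(C)=O)=C1OC.[O-]S(=O)(=O)C(F)(F)F
F9 | step 11 | N,N-dimethyl-[4-(RB-methyl)-2-(2-propyl-1,3-dioxolan-2-yl)-3-(TIPS-oxy)cyclobut-2-en-1-ylidene]ammonium triflate | C[N+](C)=C1C(C2(CCC)OCCO2)=C(O[Si](C(C)C)(C(C)C)C(C)C)C1CC3=C(OC)[C@@](C)(C/C=C(\C)CCC=C(C)C)C(=O)C(C(C)=O)=C3OC.[O-]S(=O)(=O)C(F)(F)F
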